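**Plan**

- Feature used: ring A of the 2H-chromene (C4a, C5, C6, C7, C8, C8a) has its oxygens on C7 and C8a, 1,3 to each other across C8, and the arylethyl chain on C5. Two oxidation levels lower, this ring is a 5-substituted cyclohexane-1,3-dione whose carbonyls are interchangeable.
- Retrosynthesis: cut O–Si, restore the C5–H/C6–H pair, open ring B at O1–C2 (retro-oxa-6π) and cut C4–C4a (retro-aldol to 3-methylbut-2-enal), cut the prenyl O–CH2 bond, then cut ring A at C7–C8 (retro-Claisen) and C5–C6 (retro-Michael to dimethyl malonate, one ester carbon being excised), and last the enone C=C (Wittig).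
- Forward: ring C is bought. Its side chain is grown to an enone, malonate is added, ring A closes as the dione (step 4), and one carbonyl becomes the prenyl enol ether. Ring B is then built on the α′ carbon by aldol, dehydration and oxa-6π closure, and ring A is aromatized last, before desilylation.
- Stereochemistry: the target is achiral. Every sp3 stereocentre on the way is racemic or uncontrolled and ends as an sp2 carbon.

Key step: step 4

Remark: atom numbers are those of the 2H-chromene; ring A is its carbocycle, ring B the pyran, ring C the 4-hydroxyphenyl ring. Cyclic 1,3-diones are drawn as diketo tautomers, and C7–C8/C8–C8a as well as C5–C6/C5–C4a are equivalent pairs until the dione is etherified.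

**Route**

Step 1
Reactants: 1 methyl 3-(4-hydroxyphenyl)propanoate
Product: 2 3-(4-hydroxyphenyl)propanal
Conditions: i-Bu2AlH (2.2 equiv), CH2Cl2, −78 °C; MeOH, then aq. potassium sodium tartrate
Reagents that add atoms: none
Why: Partial ester reduction with i-Bu2AlH at −78 °C should stop at the aluminium hemiacetal, which releases the aldehyde only on work-up; the first equivalent of hydride is consumed by the phenol, whose aluminium phenoxide is inert.

Step 2
Reactants: 2 3-(4-hydroxyphenyl)propanal; 3 1-(triphenylphosphoranylidene)propan-2-one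
Product: 4 (3E)-6-(4-hydroxyphenyl)hex-3-en-2-one
Conditions: CH2Cl2, 40 °C
Reagents that add atoms: none
Why: Wittig olefination with a ketone-stabilized ylide is E-selective, and the ylide is too weakly basic to be quenched by the free phenol.

Step 3
Reactants: 4 (3E)-6-(4-hydroxyphenyl)hex-3-en-2-one; 5 dimethyl malonate
Product: 6 dimethyl 2-[1-(4-hydroxyphenyl)-5-oxohexan-3-yl]propanedioate (racemic)
Conditions: NaOMe (0.2 equiv), MeOH, rt; AcOH
Reagents that add atoms: none
Why: Base-catalysed Michael addition of the malonate anion to the enone β-carbon, with the phenoxide only buffering the catalytic methoxide; the new stereocentre forms as a racemate and later becomes an sp2 carbon of ring A.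

Step 4
Reactants: 6 dimethyl 2-[1-(4-hydroxyphenyl)-5-oxohexan-3-yl]propanedioate (racemic)
Product: 7 methyl 6-[2-(4-hydroxyphenyl)ethyl]-2,4-dioxocyclohexane-1-carboxylate (racemic)
Conditions: NaOMe (2.5 equiv), MeOH, reflux; then 1 M HCl, 0 °C
Reagents that add atoms: none
Why: Methoxide reversibly forms the methyl-ketone enolate, whose terminal carbon adds to one of the two malonate ester carbonyls and expels methoxide; this is an intramolecular crossed Claisen (Dieckmann-type) condensation, and the closest known case is the ring-closing stage of the classical dimedone and 5-alkylcyclohexane-1,3-dione syntheses. The carbocycle that becomes ring A closes in a 6-(enolendo)-exo-trig mode, the enolate C=C lying inside the new ring and the ester C=O outside it. No stereocentre of consequence is set: C6 is carried over racemic from 6, C1 lies between carbonyls and epimerizes freely, and both are erased later. The selectivity needed is site selectivity among enolate acylations; the internal CH2 enolate and the malonate carbanion could only reach four-membered rings, so ring size leaves the methyl carbon as the one competent nucleophile, and the two ester groups lead to the same product. The otherwise reversible condensation is pulled forward by deprotonation of the cyclic β-dicarbonyl product, for which base beyond the equivalent held by the phenoxide is supplied, and the methyl esters match the methoxide so that ester exchange is invisible.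

Step 5
Reactants: 7 methyl 6-[2-(4-hydroxyphenyl)ethyl]-2,4-dioxocyclohexane-1-carboxylate (racemic)
Product: 9 5-[2-(4-hydroxyphenyl)ethyl]cyclohexane-1,3-dione, via keto acid 8 (not isolated)
Conditions: aq. NaOH, 90 °C; then HCl to pH 1, 90 °C
Reagents that add atoms: none
Why: Saponification followed by acid-promoted decarboxylation of the β-keto acid through the usual cyclic transition state should give the mirror-symmetric dione, the standard finish of a dimedone-type synthesis.

Step 6
Reactants: 9 5-[2-(4-hydroxyphenyl)ethyl]cyclohexane-1,3-dione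
Product: 11 5-[2-(4-{[tert-butyl(dimethyl)silyl]oxy}phenyl)ethyl]cyclohexane-1,3-dione, via bis-silyl enol ether 10 (not isolated)
Conditions: TBSCl (2.3 equiv), imidazole, DMF, rt; then AcOH–THF–H2O, rt
Reagents that add atoms: tert-butyldimethylsilyl chloride, CC(C)(C)[Si](C)(C)Cl
Why: Imidazole-mediated silylation caps both the phenol and the dione enol, and the vinylogous silyl ester, as labile as a silyl carboxylate, is hydrolysed selectively by dilute acetic acid while the aryl silyl ether stays.

Step 7
Reactants: 11 5-[2-(4-{[tert-butyl(dimethyl)silyl]oxy}phenyl)ethyl]cyclohexane-1,3-dione; 12 3-methylbut-2-en-1-ol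
Product: 13 5-[2-(4-{[tert-butyl(dimethyl)silyl]oxy}phenyl)ethyl]-3-[(3-methylbut-2-en-1-yl)oxy]cyclohex-2-en-1-one (racemic)
Conditions: PPh3, DIAD, THF, 0 °C to rt
Reagents that add atoms: none
Why: In this Mitsunobu reaction the acidic dione (pKa about 5) protonates the betaine and its enolate oxygen displaces triphenylphosphine oxide from the primary carbon of the activated alcohol; because the dione is symmetric, either oxygen gives the same racemic vinylogous ester, and this is the point at which the C7 and C8a oxygens become different.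

Step 8
Reactants: 13 5-[2-(4-{[tert-butyl(dimethyl)silyl]oxy}phenyl)ethyl]-3-[(3-methylbut-2-en-1-yl)oxy]cyclohex-2-en-1-one (racemic); 14 3-methylbut-2-enal
Product: 15 5-[2-(4-{[tert-butyl(dimethyl)silyl]oxy}phenyl)ethyl]-6-(1-hydroxy-3-methylbut-2-en-1-yl)-3-[(3-methylbut-2-en-1-yl)oxy]cyclohex-2-en-1-one (mixture of racemic diastereomers)
Conditions: LiN(i-Pr)2, THF, −78 °C; then 14, −78 °C; AcOH
Reagents that add atoms: none
Why: Kinetic deprotonation of a 3-alkoxycyclohexenone by LiN(i-Pr)2 occurs only at the α′ CH2 (Stork–Danheiser regiochemistry), the carbon that becomes C4a, and the lithium enolate adds 1,2 to the β,β-disubstituted enal (aldol addition); the two new stereocentres form without control and do not matter, since both carbons become sp2 in step 9.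

Step 9
Reactants: 15 5-[2-(4-{[tert-butyl(dimethyl)silyl]oxy}phenyl)ethyl]-6-(1-hydroxy-3-methylbut-2-en-1-yl)-3-[(3-methylbut-2-en-1-yl)oxy]cyclohex-2-en-1-one
Product: 18 tert-butyl(dimethyl)(4-{2-[2,2-dimethyl-7-[(3-methylbut-2-en-1-yl)oxy]-5,6-dihydro-2H-chromen-5-yl]ethyl}phenoxy)silane (racemic), via allylic mesylate 16 (not isolated), via cross-conjugated dienone 17 (not isolated)
Conditions: MsCl, Et3N, toluene, 0 °C; then DBU, 80 °C
Reagents that add atoms: none
Why: Mesylation and E1cB elimination should give dienone 17 as an E/Z mixture; DBU is expected to equilibrate the exocyclic alkene (reversible conjugate addition and the extended enolate formed at a terminal methyl both make the C6–exocyclic bond single), and the 6Z isomer, a 1-oxatriene with its gem-dimethyl terminus next to the carbonyl oxygen, is drained by thermal oxa-6π electrocyclization to the ring-fused 2,2-dimethyl-2H-pyran, the valence isomer favoured by the gem-dimethyl group and the ring fusion; the temperature stays well below that of a Claisen rearrangement of the prenyl vinyl ether.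

Step 10
Reactants: 18 tert-butyl(dimethyl)(4-{2-[2,2-dimethyl-7-[(3-methylbut-2-en-1-yl)oxy]-5,6-dihydro-2H-chromen-5-yl]ethyl}phenoxy)silane (racemic)
Product: 19 tert-butyl(dimethyl)(4-{2-[2,2-dimethyl-7-[(3-methylbut-2-en-1-yl)oxy]-2H-chromen-5-yl]ethyl}phenoxy)silane
Conditions: DDQ (1.05 equiv), toluene, 0 °C
Reagents that add atoms: none
Why: DDQ dehydrogenation: abstraction of the C5 hydride from the cyclohexadiene gives a cation stabilized by both ring A oxygens (the arenium ion of the product), which loses the C6 proton; this should be far faster than oxidation of the prenyl ether under anhydrous conditions at 0 °C, and the last stereocentre disappears here.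

Step 11
Reactants: 19 tert-butyl(dimethyl)(4-{2-[2,2-dimethyl-7-[(3-methylbut-2-en-1-yl)oxy]-2H-chromen-5-yl]ethyl}phenoxy)silane
Product: 20 4-{2-[2,2-dimethyl-7-[(3-methylbut-2-en-1-yl)oxy]-2H-chromen-5-yl]ethyl}phenol (CNP0337021.0)
Conditions: Bu4NF, THF, 0 °C
Reagents that add atoms: none
Why: Fluoride-induced cleavage of the aryl silyl ether, driven by Si–F bond formation, should release the ring C phenol without touching the prenyl ether or the chromene alkene.

**Compound list**

1 | methyl 3-(4-hydroxyphenyl)propanoate | COC(=O)CCc1ccc(O)cc1 | starting material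
2 | 3-(4-hydroxyphenyl)propanal | O=CCCc1ccc(O)cc1 | intermediate
3 | 1-(triphenylphosphoranylidene)propan-2-one | CC(=O)C=P(c1ccccc1)(c1ccccc1)c1ccccc1 | starting material
4 | (3E)-6-(4-hydroxyphenyl)hex-3-en-2-one | CC(=O)/C=C/CCc1ccc(O)cc1 | intermediate
5 | dimethyl malonate | COC(=O)CC(=O)OC | starting material
6 | dimethyl 2-[1-(4-hydroxyphenyl)-5-oxohexan-3-yl]propanedioate (racemic) | COC(=O)C(C(=O)OC)C(CCc1ccc(O)cc1)CC(C)=O | intermediate
7 | methyl 6-[2-(4-hydroxyphenyl)ethyl]-2,4-dioxocyclohexane-1-carboxylate (racemic; C1 epimerizable; largely enolized) | COC(=O)C1C(=O)CC(=O)CC1CCc1ccc(O)cc1 | intermediate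
8 | 6-[2-(4-hydroxyphenyl)ethyl]-2,4-dioxocyclohexane-1-carboxylic acid (racemic; not isolated) | OC(=O)C1C(=O)CC(=O)CC1CCc1ccc(O)cc1 | intermediate
9 | 5-[2-(4-hydroxyphenyl)ethyl]cyclohexane-1,3-dione (achiral) | O=C1CC(=O)CC(CCc2ccc(O)cc2)C1 | intermediate
10 | 3-{[tert-butyl(dimethyl)silyl]oxy}-5-[2-(4-{[tert-butyl(dimethyl)silyl]oxy}phenyl)ethyl]cyclohex-2-en-1-one (racemic; not isolated) | CC(C)(C)[Si](C)(C)OC1=CC(=O)CC(CCc2ccc(O[Si](C)(C)C(C)(C)C)cc2)C1 | intermediate
11 | 5-[2-(4-{[tert-butyl(dimethyl)silyl]oxy}phenyl)ethyl]cyclohexane-1,3-dione (achiral) | CC(C)(C)[Si](C)(C)Oc1ccc(CCC2CC(=O)CC(=O)C2)cc1 | intermediate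
12 | 3-methylbut-2-en-1-ol | CC(C)=CCO | starting material
13 | 5-[2-(4-{[tert-butyl(dimethyl)silyl]oxy}phenyl)ethyl]-3-[(3-methylbut-2-en-1-yl)oxy]cyclohex-2-en-1-one (racemic) | CC(C)=CCOC1=CC(=O)CC(CCc2ccc(O[Si](C)(C)C(C)(C)C)cc2)C1 | intermediate
14 | 3-methylbut-2-enal | CC(C)=CC=O | starting material
15 | 5-[2-(4-{[tert-butyl(dimethyl)silyl]oxy}phenyl)ethyl]-6-(1-hydroxy-3-methylbut-2-en-1-yl)-3-[(3-methylbut-2-en-1-yl)oxy]cyclohex-2-en-1-one (mixture of racemic diastereomers) | CC(C)=CCOC1=CC(=O)C(C(O)C=C(C)C)C(CCc2ccc(O[Si](C)(C)C(C)(C)C)cc2)C1 | intermediate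
16 | 1-{6-[2-(4-{[tert-butyl(dimethyl)silyl]oxy}phenyl)ethyl]-4-[(3-methylbut-2-en-1-yl)oxy]-2-oxocyclohex-3-en-1-yl}-3-methylbut-2-en-1-yl methanesulfonate (diastereomer mixture; not isolated) | CC(C)=CCOC1=CC(=O)C(C(OS(C)(=O)=O)C=C(C)C)C(CCc2ccc(O[Si](C)(C)C(C)(C)C)cc2)C1 | intermediate
17 | (6Z)-5-[2-(4-{[tert-butyl(dimethyl)silyl]oxy}phenyl)ethyl]-6-(3-methylbut-2-en-1-ylidene)-3-[(3-methylbut-2-en-1-yl)oxy]cyclohex-2-en-1-one (racemic; formed with its 6E isomer, the 6Z isomer shown is the one that closes; not isolated) | CC(C)=CCOC1=CC(=O)/C(=C\C=C(C)C)C(CCc2ccc(O[Si](C)(C)C(C)(C)C)cc2)C1 | intermediate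
18 | tert-butyl(dimethyl)(4-{2-[2,2-dimethyl-7-[(3-methylbut-2-en-1-yl)oxy]-5,6-dihydro-2H-chromen-5-yl]ethyl}phenoxy)silane (racemic) | CC(C)=CCOC1=CC2=C(C=CC(C)(C)O2)C(CCc2ccc(O[Si](C)(C)C(C)(C)C)cc2)C1 | intermediate
19 | tert-butyl(dimethyl)(4-{2-[2,2-dimethyl-7-[(3-methylbut-2-en-1-yl)oxy]-2H-chromen-5-yl]ethyl}phenoxy)silane | CC(C)=CCOc1cc(CCc2ccc(O[Si](C)(C)C(C)(C)C)cc2)c2c(c1)OC(C)(C)C=C2 | intermediate
20 | 4-{2-[2,2-dimethyl-7-[(3-methylbut-2-en-1-yl)oxy]-2H-chromen-5-yl]ethyl}phenol | CC(C)=CCOc1cc(CCc2ccc(O)cc2)c2c(c1)OC(C)(C)C=C2 | target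

**Count and risks**

Total step count: 11. Longest linear sequence: 11 steps (from 1 to 20).

Steps most likely to fail:

Step 9. The elimination may deliver the dienone mainly as its 6E isomer, whose diene arm points away from the carbonyl oxygen. Base-mediated isomerization to the closable 6Z form may then be slower than tautomerization or decomposition of the dienone, so that ring B does not close. The fallback sets out from 15 and builds ring B by a conjugate addition in which no alkene geometry is at stake. Oxidation of 15 with Dess–Martin periodinane would give the β-diketone 5-[2-(4-{[tert-butyl(dimethyl)silyl]oxy}phenyl)ethyl]-6-(3-methylbut-2-enoyl)-3-[(3-methylbut-2-en-1-yl)oxy]cyclohex-2-en-1-one F1. Under catalytic DBU in toluene its enol oxygen should add 6-endo to the β,β-dimethyl enone (oxa-Michael) to give 5-[2-(4-{[tert-butyl(dimethyl)silyl]oxy}phenyl)ethyl]-2,2-dimethyl-7-[(3-methylbut-2-en-1-yl)oxy]-2,3,5,6-tetrahydro-4H-chromen-4-one F2. DDQ would aromatize ring A to 5-[2-(4-{[tert-butyl(dimethyl)silyl]oxy}phenyl)ethyl]-2,2-dimethyl-7-[(3-methylbut-2-en-1-yl)oxy]-2,3-dihydro-4H-chromen-4-one F3. NaBH4 in EtOH–THF at 0 °C would give the racemic 5-[2-(4-{[tert-butyl(dimethyl)silyl]oxy}phenyl)ethyl]-2,2-dimethyl-7-[(3-methylbut-2-en-1-yl)oxy]-3,4-dihydro-2H-chromen-4-ol F4. Benzylic dehydration with catalytic p-TsOH in toluene at 60 °C then returns to the route at 19, and step 11 follows.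

Step 7. Alkylation at the central carbon of the dione, or attack through the tertiary terminus of the allyl unit, may compete with O-alkylation at the primary carbon. The fallback sets out from 11 and forms the vinyl C–O bond instead of the allyl C–O bond. Compound 11 would be condensed directly with 3-methylbut-2-en-1-ol 12 under catalytic p-TsOH in refluxing benzene with azeotropic removal of water. The alcohol is then the nucleophile at the dione carbonyl, so neither C-alkylation nor allylic transposition can arise. The route is rejoined at 13, and no compound outside the route is made (F0).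

Step 1. Collapse of the aluminium hemiacetal before the quench would lead to over-reduction to the primary alcohol, and aggregation of the aluminium phenoxide may leave ester unconverted. The fallback sets out from 1 and passes through an acyl derivative that cannot be reduced twice. MeNH(OMe)·HCl and i-PrMgCl in THF at −10 °C would convert 1 into the Weinreb amide 3-(4-hydroxyphenyl)-N-methoxy-N-methylpropanamide F5. Its stable chelated adduct with LiAlH4 in THF at 0 °C should give the aldehyde only on acidic work-up, rejoining the route at 2.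

**Further compounds**

F1 | step 9 | 5-[2-(4-{[tert-butyl(dimethyl)silyl]oxy}phenyl)ethyl]-6-(3-methylbut-2-enoyl)-3-[(3-methylbut-2-en-1-yl)oxy]cyclohex-2-en-1-one (racemic) | CC(C)=CCOC1=CC(=O)C(C(=O)C=C(C)C)C(CCc2ccc(O[Si](C)(C)C(C)(C)C)cc2)C1
F2 | step 9 | 5-[2-(4-{[tert-butyl(dimethyl)silyl]oxy}phenyl)ethyl]-2,2-dimethyl-7-[(3-methylbut-2-en-1-yl)oxy]-2,3,5,6-tetrahydro-4H-chromen-4-one (racemic) | CC(C)=CCOC1=CC2=C(C(=O)CC(C)(C)O2)C(CCc2ccc(O[Si](C)(C)C(C)(C)C)cc2)C1
F3 | step 9 | 5-[2-(4-{[tert-butyl(dimethyl)silyl]oxy}phenyl)ethyl]-2,2-dimethyl-7-[(3-methylbut-2-en-1-yl)oxy]-2,3-dihydro-4H-chromen-4-one | CC(C)=CCOc1cc(CCc2ccc(O[Si](C)(C)C(C)(C)C)cc2)c2c(c1)OC(C)(C)CC2=O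
F4 | step 9 | 5-[2-(4-{[tert-butyl(dimethyl)silyl]oxy}phenyl)ethyl]-2,2-dimethyl-7-[(3-methylbut-2-en-1-yl)oxy]-3,4-dihydro-2H-chromen-4-ol (racemic) | CC(C)=CCOc1cc(CCc2ccc(O[Si](C)(C)C(C)(C)C)cc2)c2c(c1)OC(C)(C)CC2O
F0 | step 7 | none | none
F5 | step 1 | 3-(4-hydroxyphenyl)-N-methoxy-N-methylpropanamide | CON(C)C(=O)CCc1ccc(O)cc1
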